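**Retrosynthetic overview**
1. Numbering runs along the C15 chain from the alkyne CH (C1) to C15. The strategy rests on ring A, the C6–O–C9 tetrahydrofuran: its C7 oxygen is trans to the C6 side chain and cis to the C9–C10 bond, and C10 beside C9 carries oxygen. That is the pattern left when an α-silyl allyl unit (C6–C8) adds to an α-alkoxy aldehyde (C9, C10).
2. Late disconnections: C2–C3 (Sonogashira) and C3=C4 (Takai olefination of the C4 aldehyde); the ethyl group C14–C15 comes from an alkyne.
3. Ring B (oxocane O–C7…C13) is opened at O7–C13 (Nicholas closure of a cobalt-complexed C13 propargylic cation); C13–C14 by ethynyl Grignard addition, C12–Br by enamine bromination of the C13 aldehyde.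
4. Ring A is opened at C8–C9 and O–C6: [3+2] annulation of (R)-allylsilane 7 (C4–C8) with (R)-α-alkoxy aldehyde 13 (C9–C14); the C7 silicon later becomes the C7 hydroxyl.
5. Ring order: ring A in step 10, ring B in step 18. The C10 ether that serves chelation is exchanged for the acetate before ring B is closed.

Key step: step 10

Assumption: in step 5 the enantiomer of the chiral carbene ligand that delivers the (R)-silane is used; the sense of induction would be fixed on the first run.

**Silane fragment**

Step 1
Reactants: 1 but-3-yn-1-ol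
Product: 2 4-(triisopropylsilyloxy)but-1-yne
Conditions: TIPSCl, imidazole, CH2Cl2, 0 °C → rt
Reagents that add atoms: chlorotriisopropylsilane, SMILES CC(C)[Si](Cl)(C(C)C)C(C)C
Why: Imidazole-assisted silylation of the primary alcohol; the bulky triisopropylsilyl ether is meant to survive SnCl4, peracid and BF3·OEt2 later and is too hindered to act as an internal nucleophile in step 10.

Step 2
Reactants: 2 4-(triisopropylsilyloxy)but-1-yne
Product: 4 5-(triisopropylsilyloxy)pent-2-yn-1-ol, via lithium acetylide 3 (not isolated)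
Conditions: n-BuLi, THF, −78 °C; then (CH2O)n, −78 °C → rt
Reagents that add atoms: formaldehyde (as paraformaldehyde), SMILES C=O
Why: Deprotonation of the terminal alkyne and 1,2-addition of the acetylide to formaldehyde (alkynylation) gives the propargylic alcohol; the new carbon is C8.

Step 3
Reactants: 4 5-(triisopropylsilyloxy)pent-2-yn-1-ol
Product: 5 (E)-5-(triisopropylsilyloxy)pent-2-en-1-ol
Conditions: NaAlH2(OCH2CH2OMe)2, THF, 0 °C → rt
Reagents that add atoms: none
Why: Hydroxyl-directed trans-hydroalumination of the propargylic alcohol followed by protonolysis gives the (E)-allylic alcohol.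

Step 4
Reactants: 5 (E)-5-(triisopropylsilyloxy)pent-2-en-1-ol
Product: 6 diethyl (E)-5-(triisopropylsilyloxy)pent-2-en-1-yl phosphate
Conditions: (EtO)2P(O)Cl, pyridine, DMAP (cat.), CH2Cl2, 0 °C
Reagents that add atoms: diethyl chlorophosphate, SMILES CCOP(=O)(Cl)OCC
Why: Phosphorylation of the allylic alcohol installs the leaving group suited to copper-catalysed SN2′ substitution.

Step 5
Reactants: 6 diethyl (E)-5-(triisopropylsilyloxy)pent-2-en-1-yl phosphate
Product: 7 (R)-3-(dimethylphenylsilyl)-5-(triisopropylsilyloxy)pent-1-ene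
Conditions: PhMe2Si–Bpin (1.5 equiv), CuCl (5 mol %), chiral imidazolinium salt (carbene precursor, 5.5 mol %), NaOMe, THF, 0 °C
Reagents that add atoms: (dimethylphenylsilyl)boronic acid pinacol ester, SMILES CC1(C)OB(OC1(C)C)[Si](C)(C)c1ccccc1
Why: Copper-catalysed enantioselective allylic substitution with a silyl nucleophile: the carbene–copper silyl species formed by Si–B transmetalation attacks C6 in the SN2′ sense with loss of phosphate, and the chiral ligand sets the C6 silicon-bearing centre.

**Aldehyde fragment**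

Step 6
Reactants: 8 (R)-trityl glycidyl ether; 9 allylmagnesium bromide
Product: 10 (R)-1-(trityloxy)hex-5-en-2-ol
Conditions: CuI (10 mol %), THF, −30 °C → 0 °C
Reagents that add atoms: none
Why: Copper-catalysed Grignard opening of the terminal epoxide at its CH2 carbon; the stereocentre is not touched, so C10 keeps the configuration of 8.

Step 7
Reactants: 10 (R)-1-(trityloxy)hex-5-en-2-ol
Product: 11 (R)-2-(2-naphthylmethoxy)-1-(trityloxy)hex-5-ene
Conditions: NaH, 2-(bromomethyl)naphthalene, Bu4NI (cat.), THF/DMF, 0 °C → rt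
Reagents that add atoms: 2-(bromomethyl)naphthalene, SMILES BrCc1ccc2ccccc2c1
Why: Williamson etherification; the 2-naphthylmethyl ether chelates like a benzyl ether in step 10 but can later be removed by DDQ in the presence of the terminal alkene and the arylsilane.

Step 8
Reactants: 11 (R)-2-(2-naphthylmethoxy)-1-(trityloxy)hex-5-ene
Product: 12 (R)-2-(2-naphthylmethoxy)hex-5-en-1-ol
Conditions: p-TsOH·H2O (cat.), MeOH/CH2Cl2, rt
Reagents that add atoms: none
Why: Acid-catalysed SN1 solvolysis of the trityl ether (trityl cation trapped by methanol) frees the primary alcohol, while the naphthylmethyl ether and the alkene are stable.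

Step 9
Reactants: 12 (R)-2-(2-naphthylmethoxy)hex-5-en-1-ol
Product: 13 (R)-2-(2-naphthylmethoxy)hex-5-enal
Conditions: Dess–Martin periodinane, CH2Cl2, 0 °C → rt; used at once
Reagents that add atoms: none
Why: Dess–Martin oxidation of the primary alcohol under near-neutral conditions should give the α-alkoxy aldehyde without epimerisation at C10.

**Key step**

Step 10
Reactants: 7 (R)-3-(dimethylphenylsilyl)-5-(triisopropylsilyloxy)pent-1-ene; 13 (R)-2-(2-naphthylmethoxy)hex-5-enal
Product: 15 2,5-trans silyl tetrahydrofuran (6S,7R,9R,10R; C4–C14), via β-silyl cation 14 (not isolated)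
Conditions: 13, SnCl4 (1.05 equiv), CH2Cl2, −78 °C; then 7, −78 → −45 °C
Reagents that add atoms: none
Why: SnCl4 binds the aldehyde oxygen and the C10 ether oxygen of 13 in a five-membered chelate, and the terminal carbon C8 of allylsilane 7 adds to C9 on the alkene face anti to the C6–Si bond (anti-SE2′, C8–C9 bond) to give the silicon-bridged β-silyl cation 14, in which the dimethylphenylsilyl group, a poor leaving group at low temperature, migrates from C6 to C7 instead of being lost. The tin alkoxide then displaces the bridging silicon at C6 from the rear (O–C6 bond), a five-membered closure of 5-exo-tet type with inversion at C6; the closest known reaction type is the Lewis-acid [3+2] annulation of α-substituted allylsilanes with chelating α-alkoxy aldehydes, which gives 2,5-trans silyl tetrahydrofurans. C9 is set by the chelate, which is attacked on the face away from the C11 chain (C9–O syn to C10–O); C6 is set by the (R) centre of 7 through inversion; C7 is set by the reactive conformer of 7 with the C6 hydrogen eclipsing the alkene, which leaves silicon trans to the C6 side chain. The step needs annulation to outrun loss of silicon (allyl transfer) and needs the chelate face and the anti-SE2′ face to combine as the 2,5-trans ring; the chelating arylmethyl ether, the reluctant silyl leaving group and the (R)/(R) pairing of 7 and 13 are chosen to secure this. The triisopropylsilyl ether is too hindered to trap the cation, and the terminal alkene of 13 is far less nucleophilic than the allylsilane.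

**From ring A to the ring B precursor**

Step 11
Reactants: 15 2,5-trans silyl tetrahydrofuran (6S,7R,9R,10R)
Product: 16 C10 alcohol of 15
Conditions: DDQ, CH2Cl2/pH 7 buffer, 0 °C → rt
Reagents that add atoms: none
Why: Oxidative cleavage of the arylmethyl ether by DDQ (hydride abstraction, hydrolysis of the oxocarbenium ion) frees the C10 hydroxyl; the ether must go before ring B is closed, because a C10 ether oxygen would capture the C13 cation of step 18 as a five-membered ring with loss of the arylmethyl group.

Step 12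
Reactants: 16 C10 alcohol
Product: 17 C10 acetate
Conditions: Ac2O, pyridine, DMAP (cat.), CH2Cl2, rt
Reagents that add atoms: acetic anhydride, SMILES CC(=O)OC(C)=O
Why: DMAP-catalysed acylation installs the C10 acetate of the target, whose ester oxygen is not nucleophilic enough to interfere in step 18.

Step 13
Reactants: 17 C10 acetate
Product: 19 C13 primary alcohol, via ozonide 18 (not isolated)
Conditions: O3, CH2Cl2, −78 °C (Sudan Red 7B end point); then NaBH4, MeOH, −78 → 0 °C
Reagents that add atoms: ozone, SMILES [O-][O+]=O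
Why: Ozonolysis of the terminal alkene and hydride reduction of the ozonide removes C14 and leaves the C13 alcohol; the alcohol level is needed because the peracid of step 14 would oxidise an aldehyde.

Step 14
Reactants: 19 C13 primary alcohol
Product: 20 C7,C13-diol (6S,7R,9R,10R)
Conditions: Hg(OAc)2, AcOOH (32% in AcOH), AcOH, rt
Reagents that add atoms: peracetic acid, SMILES CC(=O)OO
Why: Fleming–Tamao oxidation: ipso-mercuration removes phenyl from silicon and the peracid-induced 1,2-shift of C7 from silicon to oxygen proceeds with retention, so the C7 hydroxyl is trans to the C6 chain and cis to the C9 chain.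

Step 15
Reactants: 20 C7,C13-diol
Product: 21 C7-hydroxy C13-aldehyde
Conditions: TEMPO (10 mol %), PhI(OAc)2, CH2Cl2, rt
Reagents that add atoms: none
Why: Nitroxyl-mediated oxidation, in which the oxoammonium ion oxidises the unhindered primary C13 alcohol much faster than the secondary C7 alcohol.

Step 16
Reactants: 21 C7-hydroxy C13-aldehyde
Product: 22 (12S)-12-bromo C13-aldehyde
Conditions: (2R,5R)-2,5-diphenylpyrrolidine (20 mol %), 4,4-dibromo-2,6-di-tert-butylcyclohexa-2,5-dienone, PhCO2H (20 mol %), H2O, CH2Cl2/pentane, −40 °C; cold filtration through silica, used at once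
Reagents that add atoms: 4,4-dibromo-2,6-di-tert-butylcyclohexa-2,5-dien-1-one, SMILES CC(C)(C)C1=CC(Br)(Br)C=C(C1=O)C(C)(C)C
Why: Organocatalytic asymmetric α-bromination by enamine catalysis: the C2-symmetric amine forms the (E)-enamine across C12–C13, one phenyl group shields one face and the dienone delivers Br+ to the other, which by this shielding model should give 12S under catalyst control.

Step 17
Reactants: 22 (12S)-12-bromo C13-aldehyde
Product: 23 (12S)-bromo propargylic alcohol (C13 epimers)
Conditions: HC≡CMgBr (3.5 equiv), THF, −78 °C; AcOH quench at −78 °C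
Reagents that add atoms: ethynylmagnesium bromide, SMILES C#C[Mg]Br
Why: 1,2-Addition of the weakly basic alkynyl Grignard reagent to the aldehyde at low temperature should outpace enolisation at C12 and attack on the acetate (the first equivalent is spent on the C7 hydroxyl); the C13 carbinol forms as a mixture, which is harmless because C13 is ionised in step 18.

**Ring B and end game**

Step 18
Reactants: 23 (12S)-bromo propargylic alcohol
Product: 25 bicyclic ether with Co2(CO)6-complexed C13 alkyne (6S,7R,9R,10R,12S,13R), via hexacarbonyldicobalt alkyne complex 24 (not isolated)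
Conditions: Co2(CO)8, CH2Cl2, rt; then dilution to 0.005 M, BF3·OEt2, −20 → 0 °C
Reagents that add atoms: dicobalt octacarbonyl, SMILES O=C=[Co](=C=O)(=C=O)(=C=O)[Co](=C=O)(=C=O)(=C=O)=C=O
Why: Nicholas reaction: BF3·OEt2 ionises the cobalt-complexed propargylic alcohol to the Co2(CO)6-stabilised C13 cation, which the C7 hydroxyl (held cis to the C9 chain on ring A) captures to form the O7–C13 bond and the eight-membered ring B; ionisation is reversible, so the ether should settle in the more stable arrangement with H7 and H13 on the same side of the C7–O–C13 unit (C6 and C14 cis, 13R) and the cluster trans to the C12 bromine.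

Step 19
Reactants: 25 bicyclic cobalt complex
Product: 26 bicyclic C13 alkyne
Conditions: (NH4)2Ce(NO3)6, acetone, −10 °C
Reagents that add atoms: none
Why: Oxidative decomplexation releases the free terminal alkyne without touching the bromide, the acetate or the silyl ether.

Step 20
Reactants: 26 bicyclic C13 alkyne
Product: 27 bicyclic 13-ethyl compound
Conditions: H2 (1 atm), PtO2, EtOAc, rt
Reagents that add atoms: none
Why: Heterogeneous hydrogenation of the terminal alkyne to the ethyl group over platinum, which under neutral conditions should leave the secondary C–Br bond and the propargylic C–O bond intact.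

Step 21
Reactants: 27 bicyclic 13-ethyl compound
Product: 28 C4 primary alcohol
Conditions: HF·pyridine, pyridine, THF, 0 °C → rt
Reagents that add atoms: none
Why: Fluoride cleavage of the silyl ether under buffered, non-basic conditions that spare the acetate and the bromide.

Step 22
Reactants: 28 C4 primary alcohol
Product: 29 C4 aldehyde
Conditions: Dess–Martin periodinane, CH2Cl2, 0 °C → rt; used at once
Reagents that add atoms: none
Why: Dess–Martin oxidation gives the β-alkoxy aldehyde under non-basic conditions, which avoids β-elimination of the C6 oxygen.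

Step 23
Reactants: 29 C4 aldehyde
Product: 30 (E)-vinyl iodide (C3=C4)
Conditions: CrCl2, CHI3, THF, 0 °C → rt
Reagents that add atoms: iodoform, SMILES IC(I)I
Why: Takai olefination: the geminal dichromium species from CHI3 and CrCl2 adds to the aldehyde and eliminates to the (E)-vinyl iodide, setting the C3=C4 geometry without base.

Step 24
Reactants: 30 (E)-vinyl iodide
Product: 31 trimethylsilyl (E)-enyne
Conditions: trimethylsilylacetylene, PdCl2(PPh3)2 (5 mol %), CuI (10 mol %), i-Pr2NH, THF, rt
Reagents that add atoms: trimethylsilylacetylene, SMILES C#C[Si](C)(C)C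
Why: Sonogashira coupling of the vinyl iodide forms the C2–C3 bond with retention of the alkene geometry; the secondary alkyl bromide does not undergo oxidative addition under these conditions.

Step 25
Reactants: 31 trimethylsilyl (E)-enyne
Product: 32 target CNP0217809.2
Conditions: Bu4NF, AcOH (1:1), THF, 0 °C
Reagents that add atoms: none
Why: Fluoride-induced protodesilylation of the alkynylsilane, buffered with acetic acid so that the acetate and the secondary bromide survive, gives the terminal enyne.

**Compound list**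

1 | but-3-yn-1-ol | C#CCCO | starting material
2 | 4-(triisopropylsilyloxy)but-1-yne | C#CCCO[Si](C(C)C)(C(C)C)C(C)C | intermediate
3 | lithium acetylide of 2 | [Li]C#CCCO[Si](C(C)C)(C(C)C)C(C)C | intermediate
4 | 5-(triisopropylsilyloxy)pent-2-yn-1-ol | OCC#CCCO[Si](C(C)C)(C(C)C)C(C)C | intermediate
5 | (E)-5-(triisopropylsilyloxy)pent-2-en-1-ol | OC/C=C/CCO[Si](C(C)C)(C(C)C)C(C)C | intermediate
6 | diethyl (E)-5-(triisopropylsilyloxy)pent-2-en-1-yl phosphate | CCOP(=O)(OCC)OC/C=C/CCO[Si](C(C)C)(C(C)C)C(C)C | intermediate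
7 | (R)-3-(dimethylphenylsilyl)-5-(triisopropylsilyloxy)pent-1-ene | C=C[C@H]([Si](C)(C)c1ccccc1)CCO[Si](C(C)C)(C(C)C)C(C)C | intermediate
8 | (R)-trityl glycidyl ether | [C@H]1(COC(c2ccccc2)(c2ccccc2)c2ccccc2)CO1 | starting material
9 | allylmagnesium bromide | C=CC[Mg]Br | starting material
10 | (R)-1-(trityloxy)hex-5-en-2-ol | C=CCC[C@@H](O)COC(c1ccccc1)(c1ccccc1)c1ccccc1 | intermediate
11 | (R)-2-(2-naphthylmethoxy)-1-(trityloxy)hex-5-ene | C=CCC[C@@H](OCc1ccc2ccccc2c1)COC(c1ccccc1)(c1ccccc1)c1ccccc1 | intermediate
12 | (R)-2-(2-naphthylmethoxy)hex-5-en-1-ol | C=CCC[C@@H](OCc1ccc2ccccc2c1)CO | intermediate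
13 | (R)-2-(2-naphthylmethoxy)hex-5-enal | C=CCC[C@@H](OCc1ccc2ccccc2c1)C=O | intermediate
14 | β-silyl cation with tin alkoxide formed by C8–C9 bonding (C7 cation bridged by the C6 silicon, drawn open; ether–tin chelation not drawn) | CC(C)[Si](C(C)C)(C(C)C)OCC[C@@H]([Si](C)(C)c1ccccc1)[CH+]C[C@@H](O[Sn-](Cl)(Cl)(Cl)Cl)[C@H](OCc1ccc2ccccc2c1)CCC=C | intermediate
15 | (2S,3R,5R)-3-(dimethylphenylsilyl)-5-[(1R)-1-(2-naphthylmethoxy)pent-4-enyl]-2-[2-(triisopropylsilyloxy)ethyl]tetrahydrofuran (chain 6S,7R,9R,10R) | CC(C)[Si](C(C)C)(C(C)C)OCC[C@@H]1O[C@@H]([C@H](OCc2ccc3ccccc3c2)CCC=C)C[C@H]1[Si](C)(C)c1ccccc1 | intermediate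
16 | C10 alcohol: as 15 with (1R)-1-hydroxypent-4-enyl at C9 | CC(C)[Si](C(C)C)(C(C)C)OCC[C@@H]1O[C@@H]([C@H](O)CCC=C)C[C@H]1[Si](C)(C)c1ccccc1 | intermediate
17 | C10 acetate: as 15 with (1R)-1-acetoxypent-4-enyl at C9 | CC(C)[Si](C(C)C)(C(C)C)OCC[C@@H]1O[C@@H]([C@H](OC(C)=O)CCC=C)C[C@H]1[Si](C)(C)c1ccccc1 | intermediate
18 | ozonide (1,2,4-trioxolane) of the C13=C14 alkene of 17 | CC(C)[Si](C(C)C)(C(C)C)OCC[C@@H]1O[C@@H]([C@H](OC(C)=O)CCC2OCOO2)C[C@H]1[Si](C)(C)c1ccccc1 | intermediate
19 | C13 primary alcohol: C10 acetate, C7 silyl, chain ending in C13H2OH | CC(C)[Si](C(C)C)(C(C)C)OCC[C@@H]1O[C@@H]([C@H](OC(C)=O)CCCO)C[C@H]1[Si](C)(C)c1ccccc1 | intermediate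
20 | C7,C13-diol (6S,7R,9R,10R): 3-hydroxytetrahydrofuran with C10 acetate | CC(C)[Si](C(C)C)(C(C)C)OCC[C@@H]1O[C@@H]([C@H](OC(C)=O)CCCO)C[C@H]1O | intermediate
21 | C7-hydroxy C13-aldehyde | CC(C)[Si](C(C)C)(C(C)C)OCC[C@@H]1O[C@@H]([C@H](OC(C)=O)CCC=O)C[C@H]1O | intermediate
22 | (12S)-12-bromo C13-aldehyde | CC(C)[Si](C(C)C)(C(C)C)OCC[C@@H]1O[C@@H]([C@H](OC(C)=O)C[C@H](Br)C=O)C[C@H]1O | intermediate
23 | (12S)-12-bromo-13-hydroxy-14-yne, C13 epimers | CC(C)[Si](C(C)C)(C(C)C)OCC[C@@H]1O[C@@H]([C@H](OC(C)=O)C[C@H](Br)C(O)C#C)C[C@H]1O | intermediate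
24 | Co2(CO)6 complex of the alkyne of 23 | CC(C)[Si](C(C)C)(C(C)C)OCC[C@@H]1O[C@@H]([C@H](OC(C)=O)C[C@H](Br)C(O)C23[CH]4[Co]2(=C=O)(=C=O)(=C=O)[Co]34(=C=O)(=C=O)=C=O)C[C@H]1O | intermediate
25 | 2,8-dioxabicyclo[5.2.1]decane (6S,7R,9R,10R,12S,13R): C6 CH2CH2OTIPS, C10 OAc, C12 Br, C13 Co2(CO)6-complexed ethynyl | CC(C)[Si](C(C)C)(C(C)C)OCC[C@@H]1O[C@@H]2C[C@H]1O[C@H](C34[CH]5[Co]3(=C=O)(=C=O)(=C=O)[Co]45(=C=O)(=C=O)=C=O)[C@@H](Br)C[C@H]2OC(C)=O | intermediate
26 | as 25 with free ethynyl at C13 | CC(C)[Si](C(C)C)(C(C)C)OCC[C@@H]1O[C@@H]2C[C@H]1O[C@H](C#C)[C@@H](Br)C[C@H]2OC(C)=O | intermediate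
27 | as 25 with ethyl at C13 | CC(C)[Si](C(C)C)(C(C)C)OCC[C@@H]1O[C@@H]2C[C@H]1O[C@H](CC)[C@@H](Br)C[C@H]2OC(C)=O | intermediate
28 | C4 primary alcohol (C6 carries CH2CH2OH) | OCC[C@@H]1O[C@@H]2C[C@H]1O[C@H](CC)[C@@H](Br)C[C@H]2OC(C)=O | intermediate
29 | C4 aldehyde (C6 carries CH2CHO) | O=CC[C@@H]1O[C@@H]2C[C@H]1O[C@H](CC)[C@@H](Br)C[C@H]2OC(C)=O | intermediate
30 | (E)-vinyl iodide (C6 carries CH2CH=CHI) | I/C=C/C[C@@H]1O[C@@H]2C[C@H]1O[C@H](CC)[C@@H](Br)C[C@H]2OC(C)=O | intermediate
31 | trimethylsilyl (E)-enyne | C[Si](C)(C)C#C/C=C/C[C@@H]1O[C@@H]2C[C@H]1O[C@H](CC)[C@@H](Br)C[C@H]2OC(C)=O | intermediate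
32 | CNP0217809.2: (6S,7R,9R,10R,12S,13R)-4-bromo-3-ethyl-9-[(E)-pent-2-en-4-ynyl]-2,8-dioxabicyclo[5.2.1]decan-6-yl acetate (chain numbering for descriptors) | C#C/C=C/C[C@@H]1O[C@@H]2C[C@H]1O[C@H](CC)[C@@H](Br)C[C@H]2OC(C)=O | target

**Step count**
Total: 25 steps. Longest linear sequence: 21 steps (steps 1–5, then 10–25).

**Steps most likely to fail**

Step 10 (annulation). The β-silyl cation may lose silicon before it migrates and closes, so that allyl transfer gives the open-chain homoallylic alcohol, or addition through the non-chelated aldehyde may erode the C9 configuration. The fallback makes allyl transfer the intended first stage and builds ring A in a second stage. From 7 and 13, TiCl4 (CH2Cl2, −78 °C) should give the chelation-controlled (E)-homoallylic alcohol F1. Shi epoxidation of its internal (E)-alkene (D-fructose-derived ketone, KHSO5, buffered MeCN/dimethoxymethane, 0 °C) should give the (6R,7R)-epoxy alcohol F2 under reagent control. Camphorsulfonic acid (cat., CH2Cl2) should then close the C9 hydroxyl onto C6 with inversion to give the 3-hydroxytetrahydrofuran F3, which already carries the C7 hydroxyl. The triethylsilyl ether F4 (TESCl, imidazole), the C10 alcohol F5 (DDQ), the C10 acetate F6 (Ac2O, pyridine, DMAP) and the C13 alcohol F7 (O3; then NaBH4) follow. PPTS in MeOH at 0 °C removes the triethylsilyl group and returns to 20.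

Step 18 (Nicholas closure). The C13 cation is destabilised by the adjacent C–Br bond; it may shed the C12 proton to a bromo-enyne complex, or the eight-membered closure may be too slow against elimination and oligomerisation. The fallback carries oxygen instead of bromine at C12 through the closure and brings in bromine last by invertive displacement. From 21, L-proline-catalysed α-aminoxylation with nitrosobenzene should give the (12R)-anilinooxy aldehyde F8, and HC≡CMgBr then the propargylic alcohol F9. Co2(CO)8 followed by BF3·OEt2 gives the cyclised cobalt complex F10, and (NH4)2Ce(NO3)6 the bicyclic alkyne F11. H2 over Pd/C reduces the alkyne and cleaves the N–O bond to give the (12R)-alcohol F12, with no halogen present. CBr4 and P(n-C8H17)3 in toluene at 70 °C displace the hydroxyl with inversion and return to 27.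

Step 16 (α-bromination). The α-bromo aldehyde may epimerise at C12 by enolisation while the amine catalyst is present, or decompose on handling. The fallback fixes the new centre as soon as it forms and regenerates the aldehyde later without amine. From 21 the same bromination is quenched at −40 °C with NaBH4 in MeOH to give the configurationally stable (12S)-bromo alcohol F13, which can be purified and assayed. TEMPO with PhI(OAc)2 then oxidises only its primary alcohol and returns to 22 directly before step 17.

**Further compounds**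
F1 | step 10 | (E)-homoallylic alcohol (9R,10R), C6=C7 alkene | CC(C)[Si](C(C)C)(C(C)C)OCC/C=C/C[C@@H](O)[C@H](OCc1ccc2ccccc2c1)CCC=C
F2 | step 10 | (6R,7R)-epoxy alcohol | CC(C)[Si](C(C)C)(C(C)C)OCC[C@H]1O[C@@H]1C[C@@H](O)[C@H](OCc1ccc2ccccc2c1)CCC=C
F3 | step 10 | 3-hydroxytetrahydrofuran (6S,7R,9R,10R) with C10 naphthylmethyl ether | CC(C)[Si](C(C)C)(C(C)C)OCC[C@@H]1O[C@@H]([C@H](OCc2ccc3ccccc3c2)CCC=C)C[C@H]1O
F4 | step 10 | C7 triethylsilyl ether of F3 | CC(C)[Si](C(C)C)(C(C)C)OCC[C@@H]1O[C@@H]([C@H](OCc2ccc3ccccc3c2)CCC=C)C[C@H]1O[Si](CC)(CC)CC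
F5 | step 10 | C10 alcohol with C7 triethylsilyl ether | CC(C)[Si](C(C)C)(C(C)C)OCC[C@@H]1O[C@@H]([C@H](O)CCC=C)C[C@H]1O[Si](CC)(CC)CC
F6 | step 10 | C10 acetate with C7 triethylsilyl ether | CC(C)[Si](C(C)C)(C(C)C)OCC[C@@H]1O[C@@H]([C@H](OC(C)=O)CCC=C)C[C@H]1O[Si](CC)(CC)CC
F7 | step 10 | C13 alcohol with C10 acetate and C7 triethylsilyl ether | CC(C)[Si](C(C)C)(C(C)C)OCC[C@@H]1O[C@@H]([C@H](OC(C)=O)CCCO)C[C@H]1O[Si](CC)(CC)CC
F8 | step 18 | (12R)-12-(phenylaminooxy) C13-aldehyde | CC(C)[Si](C(C)C)(C(C)C)OCC[C@@H]1O[C@@H]([C@H](OC(C)=O)C[C@@H](ONc2ccccc2)C=O)C[C@H]1O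
F9 | step 18 | (12R)-12-(phenylaminooxy)-13-hydroxy-14-yne, C13 epimers | CC(C)[Si](C(C)C)(C(C)C)OCC[C@@H]1O[C@@H]([C@H](OC(C)=O)C[C@@H](ONc2ccccc2)C(O)C#C)C[C@H]1O
F10 | step 18 | bicyclic ether with C12 phenylaminooxy group and Co2(CO)6-complexed C13 ethynyl | CC(C)[Si](C(C)C)(C(C)C)OCC[C@@H]1O[C@@H]2C[C@H]1O[C@H](C34[CH]5[Co]3(=C=O)(=C=O)(=C=O)[Co]45(=C=O)(=C=O)=C=O)[C@H](ONc3ccccc3)C[C@H]2OC(C)=O
F11 | step 18 | bicyclic ether with C12 phenylaminooxy group and free C13 ethynyl | CC(C)[Si](C(C)C)(C(C)C)OCC[C@@H]1O[C@@H]2C[C@H]1O[C@H](C#C)[C@H](ONc3ccccc3)C[C@H]2OC(C)=O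
F12 | step 18 | bicyclic (12R)-alcohol with C13 ethyl | CC(C)[Si](C(C)C)(C(C)C)OCC[C@@H]1O[C@@H]2C[C@H]1O[C@H](CC)[C@H](O)C[C@H]2OC(C)=O
F13 | step 16 | (12S)-12-bromo C13 primary alcohol | CC(C)[Si](C(C)C)(C(C)C)OCC[C@@H]1O[C@@H]([C@H](OC(C)=O)C[C@H](Br)CO)C[C@H]1O
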